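## Analysis of the target

- Target 11 is a single carbocycle, a cyclopent-2-en-1-one. In the text, C1 is the carbonyl carbon, C2=C3 the enone alkene, C4 the fully substituted carbon carrying the acetoxy group and the 7-carboxyheptyl chain, and C5 the CH carrying the (Z)-pent-2-enyl chain. In the compound names the ring is numbered as a cyclopent-2-en-1-yl substituent, so text C4 = name C1, text C1 = name C4, and C5 = C5.
- C4 and C5 are contiguous stereocenters, (4R,5S) in the text numbering and (1R,5S) in the names. The two carbon chains are cis and the acetoxy group is trans to the pentenyl chain.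
- A third stereo-element is the Z alkene, one CH2 away from C5. The chain on C4 ends in a free carboxylic acid.
- C5–H is α to the C1 ketone and β to the C4 acetate. Enolization would epimerize C5 towards the probably more stable trans-dialkyl isomer, and the same enolate can expel the acetate, so no base may touch the ring once it exists.
- The difficulty is a tetrasubstituted C–O stereocenter next to an epimerizable carbon, in a contra-thermodynamic cis-dialkyl relation, with the absolute configuration to be set without resident chirality.
- The array O=C1–C2=C3–C4(–O), closed by the C4–C5 bond and with the C4 oxygen trans to the C5 substituent, maps atom for atom onto a 2,5-disubstituted furan plus its exocyclic carbinol carbon. Ring O becomes the C1 carbonyl oxygen, furan C2/C3/C4/C5 become C1/C2/C3/C4, and the carbinol carbon becomes C5. The route exploits this feature.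

## Retrosynthetic reasoning

**11 ⇒ 10 ⇒ 9.** The acid and the acetate are adjusted last, under acid only. 11 comes from tert-butyl ester 10 by acidolysis, and 10 from tertiary alcohol 9 by Lewis-acid-catalysed acetylation. No C–C bond or stereocenter is involved, and the ring never meets base.

**9 ⇒ 8 (key disconnection).** The C4–C5 ring bond and the C4–OH bond are cut, and the C1 carbonyl oxygen is reconnected to C4. This turns the cyclopentenone into the 2,5-disubstituted furylcarbinol 8.
- The cut is made here because C4 already sits at the oxidation level of a furan α-carbon, and because the trans relation of the C4 oxygen to the C5 chain is what a conrotatory pentadienyl-cation closure delivers.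
- The gain is that the ring, the tetrasubstituted C4 and the C4/C5 relation all come from one step. The only stereocenter of 8 is erased on ionization, so 8 can be made racemic.
- The forward reaction has to ionize 8, take up the C4 oxygen from the aqueous medium at the chain-bearing furan carbon, and close the ring under control of a chiral counter-anion.

**8 ⇒ 5 + 7 (7 from 6).** The bond between the furan carbon and the first CH2 of the acid chain is cut as an sp2–sp3 cross-coupling of bromofuran 5 with alkylzinc 7, made from bromo ester 6. The ester-bearing chain is thus put on after all organolithium chemistry is finished, so the ester needs no protection beyond its tert-butyl group.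

**5 ⇒ 4 + 2 (4 from 3, 2 from 1).** The bond between the carbinol carbon and the furan is cut as the addition of furyllithium 4, from dibromofuran 3, to aldehyde 2. The Z alkene is bought in with leaf alcohol 1, so no olefination or semi-hydrogenation is needed.

## Alternatives that were turned down

Alternative 1: the textbook disconnection, ring-closing metathesis at C2=C3.
- Disconnection: the C2=C3 bond, leading back to acyclic dienone A1, whose two stereocenters would be set by an aldol-type addition to a vinyl ketone.
- Forward key step: ring closure with the second-generation Grubbs catalyst.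
- Turned down because the pentenyl alkene and the C4 vinyl group of A1 can close a cyclopentene of their own, in competition with the enone ring.
- The tetrasubstituted carbinol would need a ketone aldol of an α-branched enolate, which has weak facial bias and reverts easily.
- All stereochemistry would still be built acyclically, over roughly twice the number of steps.

Alternative 2: oxidative furan opening and intramolecular aldol.
- Disconnection: the C4–C5 bond as an aldol, leading back to cis-enedione A3, obtained by oxidizing 2,5-dialkylfuran A2.
- Forward key step: base- or amine-mediated 5-ring aldol of A3.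
- Turned down because A3 has two equivalent enolizable CH2 groups flanking two equivalent ketones, so the aldol has no regiochemical bias and a constitutional isomer is expected alongside.
- The oxidants that open furans also attack the skipped Z alkene.
- The aldol needs the very basic conditions that epimerize and isomerize the product, and neither relative nor absolute configuration has a control element.

Alternative 3: desymmetrizing 1,2-addition to a cyclopentenedione.
- Disconnection: the bond from C4 to the acid chain, leading back to prochiral dione A4.
- Forward key step: enantiotopos-selective addition of an eight-carbon organometallic to one carbonyl of A4.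
- Turned down because the C–H between the two carbonyls of A4 is acidic enough to quench the organometallic.
- Any addition that does occur should come anti to the pentenyl group, placing the new chain trans to it, which gives the C4 epimer of the required compound.
- Discrimination of the two carbonyls would also need an unprecedented catalyst.

Key step: step 4

Assumption: the (R)-configured catalyst of step 4 is taken to give the (1R,5S) product. The sense of induction cannot be derived from precedent, and the (S)-configured catalyst would be used if the opposite sense results. Compounds 1, 3 and 6 are taken as catalog compounds.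

## Route

Step 1
Reactants: 1 (3Z)-hex-3-en-1-ol
Product: 2 (3Z)-hex-3-enal
Conditions: Dess–Martin periodinane (1.1 equiv), NaHCO3, CH2Cl2, 0 °C; used at once as a dried solution
Reagents that add atoms: none
Why: Dess–Martin oxidation of a primary alcohol under buffered, non-basic conditions with short contact, so that the skipped Z alkene should not move into conjugation.

Step 2
Reactants: 3 2,5-dibromofuran; 2 (3Z)-hex-3-enal
Product: 5 (3Z)-1-(5-bromofuran-2-yl)hex-3-en-1-ol (racemic), via 5-bromofuran-2-yllithium 4 (not isolated)
Conditions: n-BuLi (1.0 equiv), Et2O, −78 °C; then 2, −78 °C; aq NH4Cl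
Reagents that add atoms: none
Why: Bromine–lithium exchange of one C–Br bond gives 4, which should add 1,2 to the aldehyde at −78 °C faster than it deprotonates it. The carbinol center is left racemic on purpose, since step 4 erases it.

Step 3
Reactants: 5 (3Z)-1-(5-bromofuran-2-yl)hex-3-en-1-ol; 6 tert-butyl 8-bromooctanoate
Product: 8 tert-butyl 8-{5-[(3Z)-1-hydroxyhex-3-en-1-yl]furan-2-yl}octanoate (racemic), via (8-tert-butoxy-8-oxooctyl)zinc bromide 7 (not isolated)
Conditions: 6, Zn dust, LiCl, THF, 50 °C; then 5, Pd(OAc)2 (2 mol%), 2-dicyclohexylphosphino-2',6'-dimethoxybiphenyl (4 mol%), THF, 25 °C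
Reagents that add atoms: none
Why: Negishi sp2–sp3 coupling: the alkylzinc bromide from direct zinc insertion tolerates the tert-butyl ester. Oxidative addition of the furyl C–Br bond to zerovalent palladium, transmetalation and reductive elimination should outrun protonolysis of the organozinc by the free hydroxyl, and the bulky biarylphosphine suppresses β-hydride elimination.

Step 4
Reactants: 8 tert-butyl 8-{5-[(3Z)-1-hydroxyhex-3-en-1-yl]furan-2-yl}octanoate
Product: 9 tert-butyl 8-[(1R,5S)-1-hydroxy-4-oxo-5-[(2Z)-pent-2-en-1-yl]cyclopent-2-en-1-yl]octanoate
Conditions: (R)-3,3'-bis(2,4,6-triisopropylphenyl)-1,1'-binaphthyl-2,2'-diyl N-(trifluoromethanesulfonyl)phosphoramide (10 mol%), H2O (10 equiv), toluene, 40 °C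
Reagents that add atoms: water, O
Why: Proposed new method: the acid ionizes the furylcarbinol to a furfuryl (2-alkylidenefuranium) cation, water adds at the chain-bearing furan carbon, and opening of the hemiketal gives a 1,4-dihydroxypentadienyl cation that closes by conrotatory 4π-electron electrocyclization, forming the C4–C5 bond and, after proton loss, the enone. The closest known reactions are the racemic Piancatelli rearrangement of 5-alkyl-2-furyl carbinols with allylic carbinol substituents under aqueous acid, and the enantioselective aza-Piancatelli and Nazarov cyclizations under chiral phosphoric acid or N-triflylphosphoramide catalysis; new is the enantioselective version with water as the nucleophile. The five-membered carbocycle is the only ring closed, by electrocyclic closure between the former carbinol carbon and the former furan C5. Relative configuration: the pentenyl group sits outside at one terminus and the hydroxyl outside at the oxocarbenium terminus (π-donor outward, alkyl chain inside), so conrotation should place OH trans to the pentenyl group and the two carbon chains cis, as is general for Piancatelli rearrangements. Absolute configuration: the sense of conrotation is set by the chiral phosphoramide anion, hydrogen-bonded to both hydroxyls of the cation in the non-polar medium. Ionization erases the carbinol stereocenter of 8, so both enantiomers of 8 converge on one product. The step needs electrocyclization to win over E1 loss to a dienylfuran and over hydration to the open enedione, which the cation-stabilizing 5-alkylfuran and the water-poor medium favor, and the mild non-basic conditions should leave C5 unenolized.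

Step 5
Reactants: 9 tert-butyl 8-[(1R,5S)-1-hydroxy-4-oxo-5-[(2Z)-pent-2-en-1-yl]cyclopent-2-en-1-yl]octanoate
Product: 10 tert-butyl 8-[(1R,5S)-1-(acetyloxy)-4-oxo-5-[(2Z)-pent-2-en-1-yl]cyclopent-2-en-1-yl]octanoate
Conditions: Ac2O (3 equiv), Sc(OTf)3 (2 mol%), MeCN, −20 °C
Reagents that add atoms: acetic anhydride, CC(=O)OC(C)=O
Why: Sc(OTf)3-catalysed acylation of a tertiary alcohol; under acid neither C5 enolate formation (epimerization) nor β-elimination is opened. Ionization at C4 is disfavoured because the cation would be conjugated with the enone carbonyl, so C4 and C5 should stay untouched.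

Step 6
Reactants: 10 tert-butyl 8-[(1R,5S)-1-(acetyloxy)-4-oxo-5-[(2Z)-pent-2-en-1-yl]cyclopent-2-en-1-yl]octanoate
Product: 11 8-[(1R,5S)-1-(acetyloxy)-4-oxo-5-[(2Z)-pent-2-en-1-yl]cyclopent-2-en-1-yl]octanoic acid
Conditions: CF3CO2H/CH2Cl2 (1:4), 0 °C
Reagents that add atoms: none
Why: Acidolysis of the tert-butyl ester, with the tert-butyl cation lost as 2-methylpropene. The tertiary acetate should not ionize for the reason given in step 5, and no base is used, so C5 keeps its configuration.

## Compound list

1 | (3Z)-hex-3-en-1-ol | CC/C=C\CCO | starting material
2 | (3Z)-hex-3-enal | CC/C=C\CC=O | intermediate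
3 | 2,5-dibromofuran | Brc1ccc(Br)o1 | starting material
4 | 5-bromofuran-2-yllithium | [Li]c1ccc(Br)o1 | intermediate
5 | (3Z)-1-(5-bromofuran-2-yl)hex-3-en-1-ol (racemic) | CC/C=C\CC(O)c1ccc(Br)o1 | intermediate
6 | tert-butyl 8-bromooctanoate | CC(C)(C)OC(=O)CCCCCCCBr | starting material
7 | (8-tert-butoxy-8-oxooctyl)zinc bromide | CC(C)(C)OC(=O)CCCCCCC[Zn]Br | intermediate
8 | tert-butyl 8-{5-[(3Z)-1-hydroxyhex-3-en-1-yl]furan-2-yl}octanoate (racemic) | CC/C=C\CC(O)c1ccc(CCCCCCCC(=O)OC(C)(C)C)o1 | intermediate
9 | tert-butyl 8-[(1R,5S)-1-hydroxy-4-oxo-5-[(2Z)-pent-2-en-1-yl]cyclopent-2-en-1-yl]octanoate | CC/C=C\C[C@@H]1C(=O)C=C[C@@]1(CCCCCCCC(=O)OC(C)(C)C)O | intermediate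
10 | tert-butyl 8-[(1R,5S)-1-(acetyloxy)-4-oxo-5-[(2Z)-pent-2-en-1-yl]cyclopent-2-en-1-yl]octanoate | CC/C=C\C[C@@H]1C(=O)C=C[C@@]1(CCCCCCCC(=O)OC(C)(C)C)OC(C)=O | intermediate
11 | 8-[(1R,5S)-1-(acetyloxy)-4-oxo-5-[(2Z)-pent-2-en-1-yl]cyclopent-2-en-1-yl]octanoic acid | CC/C=C\C[C@@H]1C(=O)C=C[C@@]1(CCCCCCCC(=O)O)OC(C)=O | target

## Step count and least certain steps

Total step count: 6. Longest linear sequence: 6 steps (1 → 2 → 5 → 8 → 9 → 10 → 11). The branch 6 → 7 is made in the flask of step 3.

**Step 4 (key step, proposed new method).**
- Most likely failure: loss of enantiocontrol. Water-solvated, loosely paired cations can cyclize without guidance from the chiral anion, and the outward preference of the hydroxyl may not be complete.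
- Second failure mode: E1 loss of the allylic proton from the furfuryl cation.
- Fallback with known chemistry, setting out from 8: the racemic Piancatelli rearrangement with Dy(OTf)3 (10 mol%) in t-BuOH/H2O at 80 °C should give 9 as the racemate. That is 9 together with its enantiomer tert-butyl 8-[(1S,5R)-1-hydroxy-4-oxo-5-[(2Z)-pent-2-en-1-yl]cyclopent-2-en-1-yl]octanoate F1.
- The two are separated by preparative chromatography on an amylose tris(3,5-dimethylphenylcarbamate) stationary phase, and the route is rejoined at 9.

**Step 2.**
- Most likely failure: the basic furyllithium deprotonates the doubly activated α-CH2 of 2, and the alkene then migrates into conjugation, which lowers conversion and diverts material to the adduct of the 2-enal.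
- Fallback, setting out from 4, reverses the polarity so that no β,γ-unsaturated carbonyl compound is needed. Quenching 4 with DMF gives 5-bromofuran-2-carbaldehyde F2.
- Separately, (2Z)-pent-2-en-1-ol is converted with N-chlorosuccinimide and Me2S into (2Z)-1-chloropent-2-ene F3. Activated barium (from BaI2 and lithium biphenylide) at −78 °C turns this into [(2Z)-pent-2-en-1-yl]barium chloride F4.
- Allylbarium reagents add to aldehydes through the unsubstituted carbon with retention of the alkene geometry, so F4 and F2 should give 5, where the route is rejoined.

**Step 3.**
- Most likely failure: protonolysis of the alkylzinc by the free hydroxyl, and decomposition of the electron-rich bromofurylcarbinol in the presence of zinc salts before oxidative addition.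
- Fallback, setting out from 3 and 7, changes the order. Coupling 7 with excess 3 under the same palladium catalyst gives tert-butyl 8-(5-bromofuran-2-yl)octanoate F5, which has no hydroxyl.
- Bromine–lithium exchange on F5 with n-BuLi at −90 °C, faster than attack on the tert-butyl ester, gives {5-[8-(tert-butoxy)-8-oxooctyl]furan-2-yl}lithium F6. Addition of 2 then rejoins the route at 8.

**Step 5.**
- Most likely failure: slow acylation of the hindered tertiary hydroxyl, leaving the Lewis acid time to cleave the tert-butyl ester or to enolize C5.
- Fallback, setting out from 9, removes the acid-labile group first. Acidolysis with CF3CO2H in CH2Cl2 at 0 °C gives 8-[(1R,5S)-1-hydroxy-4-oxo-5-[(2Z)-pent-2-en-1-yl]cyclopent-2-en-1-yl]octanoic acid F7.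
- F7 can then be acetylated under forcing conditions, Ac2O as co-solvent with Sc(OTf)3, to the mixed anhydride acetic 8-[(1R,5S)-1-(acetyloxy)-4-oxo-5-[(2Z)-pent-2-en-1-yl]cyclopent-2-en-1-yl]octanoic anhydride F8, which is not isolated.
- Hydrolysis of the anhydride in THF/H2O at 25 °C leaves the tertiary acetate intact and rejoins the route at 11.

## Further compounds

F1 | step 4 | tert-butyl 8-[(1S,5R)-1-hydroxy-4-oxo-5-[(2Z)-pent-2-en-1-yl]cyclopent-2-en-1-yl]octanoate | CC/C=C\C[C@H]1C(=O)C=C[C@]1(CCCCCCCC(=O)OC(C)(C)C)O
F2 | step 2 | 5-bromofuran-2-carbaldehyde | O=Cc1ccc(Br)o1
F3 | step 2 | (2Z)-1-chloropent-2-ene | CC/C=C\CCl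
F4 | step 2 | [(2Z)-pent-2-en-1-yl]barium chloride | CC/C=C\C[Ba]Cl
F5 | step 3 | tert-butyl 8-(5-bromofuran-2-yl)octanoate | CC(C)(C)OC(=O)CCCCCCCc1ccc(Br)o1
F6 | step 3 | {5-[8-(tert-butoxy)-8-oxooctyl]furan-2-yl}lithium | CC(C)(C)OC(=O)CCCCCCCc1ccc([Li])o1
F7 | step 5 | 8-[(1R,5S)-1-hydroxy-4-oxo-5-[(2Z)-pent-2-en-1-yl]cyclopent-2-en-1-yl]octanoic acid | CC/C=C\C[C@@H]1C(=O)C=C[C@@]1(CCCCCCCC(=O)O)O
F8 | step 5 | acetic 8-[(1R,5S)-1-(acetyloxy)-4-oxo-5-[(2Z)-pent-2-en-1-yl]cyclopent-2-en-1-yl]octanoic anhydride | CC/C=C\C[C@@H]1C(=O)C=C[C@@]1(CCCCCCCC(=O)OC(C)=O)OC(C)=O
A1 | alternative 1 | tert-butyl (9R,10S)-9-(acetyloxy)-9-ethenyl-11-oxo-10-[(2Z)-pent-2-en-1-yl]tridec-12-enoate | CC/C=C\C[C@H](C(=O)C=C)[C@](C=C)(CCCCCCCC(=O)OC(C)(C)C)OC(C)=O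
A2 | alternative 2 | tert-butyl 8-{5-[(3Z)-hex-3-en-1-yl]furan-2-yl}octanoate | CC/C=C\CCc1ccc(CCCCCCCC(=O)OC(C)(C)C)o1
A3 | alternative 2 | tert-butyl (10Z,15Z)-9,12-dioxooctadeca-10,15-dienoate | CC/C=C\CCC(=O)/C=C\C(=O)CCCCCCCC(=O)OC(C)(C)C
A4 | alternative 3 | 2-[(2Z)-pent-2-en-1-yl]cyclopent-4-ene-1,3-dione | CC/C=C\CC1C(=O)C=CC1=O
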